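**Plan**

1. The core is numbered as 7-oxabicyclo[4.1.0]hept-3-ene: C1 is the quaternary epoxide carbon with the butenoate chain, C2 and C5 are the carbinols, C3 carries the heptenyl group, C4 the CH2OH, C6 is the epoxide CH. Working backwards, the acid is freed last, both carbinols come from ketones, and the epoxide comes from the C1=C6 alkene of a quinone monoketal, which is the dearomatised form of a hexasubstituted hydroquinone (aromatic oxidation level as temporary helper).
2. The arene is cut at C4–C5 and C2–C3, the two bonds tying the tetrasubstituted C3=C4 unit to the two oxygen-bearing carbons. This gives an ynal (C3≡C4; the formyl group activates and later becomes CH2OH) and a 2-silyloxyfuran (C5, C6, C1, C2).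
3. The enabling feature is that C2 and C5 are para-related oxygenated carbons of the six-membered ring flanking C3=C4. This is the pattern left when a 2-silyloxyfuran adds to an alkyne across its C2/C5 and the strained 7-oxanorbornadiene opens; the furan ring oxygen becomes O–C2 and the silyloxy oxygen O–C5.
4. Forward: the ynal (two steps) and the furan (three steps) are joined in the cycloaddition/ring-opening, which makes the only carbocycle with all six substituents in place. O-methylation, aldehyde reduction and oxidative dearomatisation follow, then the epoxide ring, two ketone reductions and saponification.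
5. Stereochemistry: C1/C6 from a tartrate-mediated enantioselective nucleophilic epoxidation; C5 from hydride attack anti to the epoxide; C2 from hydroxyl-directed hydride delivery syn to the epoxide; the E-alkenes from (E)-oct-2-enal and an E-selective cross-metathesis.

Key step: step 6

Remark on the chemistry: the enantiomer of diisopropyl tartrate that gives the (1R,6S)-epoxide in step 10 is fixed in a first screen, and the route is written for it.

**Route**

Step 1
Reactants: 1 (E)-oct-2-enal
Product: 2 (3E)-1,1-dibromonona-1,3-diene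
Conditions: CBr4 (2 equiv), PPh3 (4 equiv), CH2Cl2, 0 °C
Reagents that add atoms: carbon tetrabromide, BrC(Br)(Br)Br
Why: Corey–Fuchs dibromo-olefination is a Wittig reaction of the ylide formed from CBr4 and PPh3 with the aldehyde and should leave the existing E-alkene untouched.

Step 2
Reactants: 2 (3E)-1,1-dibromonona-1,3-diene
Product: 4 (4E)-dec-4-en-2-ynal, via lithium acetylide 3 (not isolated)
Conditions: n-BuLi (2.1 equiv), THF, −78 °C; then DMF, −78 to 0 °C; reverse quench into aq. KH2PO4
Reagents that add atoms: N,N-dimethylformamide, CN(C)C=O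
Why: In the second stage of the Corey–Fuchs sequence, lithium–bromine exchange, rearrangement and deprotonation give acetylide 3, which is formylated by DMF; the acidic reverse quench should keep the liberated amine from adding to the ynal.

Step 3
Reactants: 5 4-bromofuran-2(5H)-one; 6 allyltributylstannane
Product: 7 4-(prop-2-en-1-yl)furan-2(5H)-one
Conditions: Pd2(dba)3 (2.5 mol %), P(2-furyl)3 (10 mol %), THF, 50 °C
Reagents that add atoms: none
Why: Stille cross-coupling: zerovalent palladium adds readily to the C–Br bond of the vinylogous acyl bromide and the allyl group is transferred from tin under neutral conditions, which should keep the new double bond out of conjugation.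

Step 4
Reactants: 7 4-(prop-2-en-1-yl)furan-2(5H)-one; 8 methyl methacrylate
Product: 9 methyl (2E)-2-methyl-4-(5-oxo-2,5-dihydrofuran-3-yl)but-2-enoate
Conditions: second-generation Grubbs catalyst (H2IMes)(PCy3)Cl2Ru=CHPh (5 mol %), methyl methacrylate (10 equiv), CH2Cl2, 40 °C
Reagents that add atoms: none
Why: Olefin cross-metathesis of a terminal alkene with a 1,1-disubstituted acrylate that hardly homodimerises; the excess acrylate should drive the reaction to the thermodynamically favoured E-trisubstituted enoate.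

Step 5
Reactants: 9 methyl (2E)-2-methyl-4-(5-oxo-2,5-dihydrofuran-3-yl)but-2-enoate
Product: 10 methyl (2E)-4-{5-[(tert-butyldimethylsilyl)oxy]furan-3-yl}-2-methylbut-2-enoate
Conditions: TBSOTf, Et3N, CH2Cl2, 0 °C
Reagents that add atoms: tert-butyldimethylsilyl trifluoromethanesulfonate, CC(C)(C)[Si](C)(C)OS(=O)(=O)C(F)(F)F
Why: Soft enolisation of a butenolide (O-silylation, then deprotonation at the ring CH2) gives the 2-silyloxyfuran; loss of the ring proton should win over loss of a side-chain proton because only it leads to the aromatic furan.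

Step 6
Reactants: 4 (4E)-dec-4-en-2-ynal; 10 methyl (2E)-4-{5-[(tert-butyldimethylsilyl)oxy]furan-3-yl}-2-methylbut-2-enoate
Product: 13 methyl (2E)-4-{4-formyl-3-[(1E)-hept-1-en-1-yl]-2,5-dihydroxyphenyl}-2-methylbut-2-enoate, via oxanorbornadiene cycloadduct 11 (not isolated), via aryl silyl ether 12 (not isolated)
Conditions: CH2Cl2, 0 °C to rt; then K2CO3 (cat.), MeOH, 0 °C, under argon
Reagents that add atoms: none
Why: The electron-rich 2-silyloxyfuran 10 and the ynal 4 should combine in a normal-demand, asynchronous [4+2] cycloaddition (furan C5 to the alkyne carbon β to the formyl group, furan C2 to the α carbon) to give the 7-oxanorbornadiene 11, whose bridgehead silyloxy group then pushes out the oxygen bridge; proton loss from the other bridgehead gives arene 12, and its aryl silyl ether is methanolysed to 13. The closest known reaction type is the Diels–Alder/ring-opening benzannulation of 2-alkoxy- and 2-silyloxyfurans with acetylenic esters and ketones, which gives para-oxygenated phenols. The only ring closed is the six-membered carbocycle, formed by intermolecular [4+2] cycloaddition across furan C2 and C5, and the oxygen bridge of the bicycle is opened again in the same flask. No stereocentre survives, because the two bridgehead centres of 11 are flattened on aromatisation. The step needs regioselectivity, secured by matching the most nucleophilic furan terminus (C5, vinylogous to the silyloxy donor) with the most electrophilic alkyne carbon (β to CHO), and chemoselectivity for the alkyne over the formyl group and the three alkenes, which follows from the formyl-activated alkyne being the only strongly activated 2π partner. Release of the strain of the oxanorbornadiene and the gain of aromaticity should make the sequence irreversible.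

Step 7
Reactants: 13 methyl (2E)-4-{4-formyl-3-[(1E)-hept-1-en-1-yl]-2,5-dihydroxyphenyl}-2-methylbut-2-enoate
Product: 14 methyl (2E)-4-{4-formyl-3-[(1E)-hept-1-en-1-yl]-5-hydroxy-2-methoxyphenyl}-2-methylbut-2-enoate
Conditions: MeI (1.1 equiv), K2CO3 (1.0 equiv), DMF, 0 °C to rt, under argon
Reagents that add atoms: iodomethane, CI
Why: Williamson etherification: the hydroxyl ortho to the formyl group is held in a hydrogen-bonded chelate and its phenoxide is the weaker nucleophile, so methylation should go to the other hydroxyl, as it does with 2,5-dihydroxybenzaldehyde.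

Step 8
Reactants: 14 methyl (2E)-4-{4-formyl-3-[(1E)-hept-1-en-1-yl]-5-hydroxy-2-methoxyphenyl}-2-methylbut-2-enoate
Product: 15 methyl (2E)-4-{3-[(1E)-hept-1-en-1-yl]-5-hydroxy-4-(hydroxymethyl)-2-methoxyphenyl}-2-methylbut-2-enoate
Conditions: NaBH4, MeOH, 0 °C
Reagents that add atoms: none
Why: Borohydride reduction of an aryl aldehyde, which the α-methyl enoate should survive, turns the activating formyl group into the hydroxymethyl group of the target.

Step 9
Reactants: 15 methyl (2E)-4-{3-[(1E)-hept-1-en-1-yl]-5-hydroxy-4-(hydroxymethyl)-2-methoxyphenyl}-2-methylbut-2-enoate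
Product: 16 methyl (2E)-4-{5-[(1E)-hept-1-en-1-yl]-4-(hydroxymethyl)-6,6-dimethoxy-3-oxocyclohexa-1,4-dien-1-yl}-2-methylbut-2-enoate
Conditions: PhI(OAc)2, MeOH, 0 °C
Reagents that add atoms: methanol, CO
Why: Oxidative dearomatisation of a para-methoxyphenol by trivalent iodine: methanol adds at the methoxy-bearing para carbon to give the quinone monoketal, which differentiates the two future carbinol carbons.

Step 10
Reactants: 16 methyl (2E)-4-{5-[(1E)-hept-1-en-1-yl]-4-(hydroxymethyl)-6,6-dimethoxy-3-oxocyclohexa-1,4-dien-1-yl}-2-methylbut-2-enoate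
Product: 17 methyl (2E)-4-[(1R,6S)-3-[(1E)-hept-1-en-1-yl]-4-(hydroxymethyl)-2,2-dimethoxy-5-oxo-7-oxabicyclo[4.1.0]hept-3-en-1-yl]-2-methylbut-2-enoate
Conditions: Ph3COOH, NaN(SiMe3)2, diisopropyl tartrate (antipode giving 17), toluene, −50 °C; aq. NH4Cl quench
Reagents that add atoms: triphenylmethyl hydroperoxide, OOC(c1ccccc1)(c1ccccc1)c1ccccc1
Why: Tartrate-mediated nucleophilic (Weitz–Scheffer-type) epoxidation of a hydroxymethyl quinone monoketal: the sodium alkoxide of the hydroxymethyl group, the tartrate and the trityl peroxide form a chiral aggregate that should deliver the peroxide to one face of the trisubstituted enone alkene, setting C1 and C6 together, while the tetrasubstituted, diene-conjugated alkene next to the alkoxide is the less electrophilic one.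

Step 11
Reactants: 17 methyl (2E)-4-[(1R,6S)-3-[(1E)-hept-1-en-1-yl]-4-(hydroxymethyl)-2,2-dimethoxy-5-oxo-7-oxabicyclo[4.1.0]hept-3-en-1-yl]-2-methylbut-2-enoate
Product: 18 methyl (2E)-4-[(1R,5R,6R)-3-[(1E)-hept-1-en-1-yl]-5-hydroxy-4-(hydroxymethyl)-2,2-dimethoxy-7-oxabicyclo[4.1.0]hept-3-en-1-yl]-2-methylbut-2-enoate
Conditions: NaBH4, CeCl3·7H2O, MeOH, −78 °C
Reagents that add atoms: none
Why: Luche 1,2-reduction: hydride should attack the C5 carbonyl anti to the epoxide oxygen (Felkin–Anh-type approach antiperiplanar to the C6–O bond), which sets C5 with the hydroxyl cis to the epoxide, and the conditions spare the enoate and the ketal.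

Step 12
Reactants: 18 methyl (2E)-4-[(1R,5R,6R)-3-[(1E)-hept-1-en-1-yl]-5-hydroxy-4-(hydroxymethyl)-2,2-dimethoxy-7-oxabicyclo[4.1.0]hept-3-en-1-yl]-2-methylbut-2-enoate
Product: 19 methyl (2E)-4-[(1R,5R,6R)-3-[(1E)-hept-1-en-1-yl]-5-hydroxy-4-(hydroxymethyl)-2-oxo-7-oxabicyclo[4.1.0]hept-3-en-1-yl]-2-methylbut-2-enoate
Conditions: 48% aq. HF, MeCN, 0 °C
Reagents that add atoms: water, O
Why: Acid-catalysed ketal hydrolysis: ionisation at C2 gives an oxocarbenium ion stabilised by the C3=C4 diene system, so the ketal should open under conditions mild enough to leave the epoxide, the allylic alcohol and the ester intact.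

Step 13
Reactants: 19 methyl (2E)-4-[(1R,5R,6R)-3-[(1E)-hept-1-en-1-yl]-5-hydroxy-4-(hydroxymethyl)-2-oxo-7-oxabicyclo[4.1.0]hept-3-en-1-yl]-2-methylbut-2-enoate
Product: 20 methyl (2E)-4-[(1S,2R,5R,6R)-3-[(1E)-hept-1-en-1-yl]-2,5-dihydroxy-4-(hydroxymethyl)-7-oxabicyclo[4.1.0]hept-3-en-1-yl]-2-methylbut-2-enoate
Conditions: Me4NBH(OAc)3, MeCN/AcOH, −30 to 0 °C
Reagents that add atoms: none
Why: Proposed new method: ligand exchange should bind the borohydride to the C5 hydroxyl (and the neighbouring CH2OH) on the epoxide-bearing face, from where the B–H bond can reach the acid-activated C2 carbonyl across the ring in a boat-like transition state, while the free reagent is too weak a hydride donor to reduce the dienone from the other face, so hydride should arrive syn to the epoxide and give the C2 hydroxyl trans to it (2R); the closest known reaction type is the hydroxyl-directed (Evans–Saksena) triacetoxyborohydride reduction of β-hydroxy ketones, here stretched to a cyclic γ-hydroxy enone.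

Step 14
Reactants: 20 methyl (2E)-4-[(1S,2R,5R,6R)-3-[(1E)-hept-1-en-1-yl]-2,5-dihydroxy-4-(hydroxymethyl)-7-oxabicyclo[4.1.0]hept-3-en-1-yl]-2-methylbut-2-enoate
Product: 21 (2E)-4-[(1S,2R,5R,6R)-3-[(1E)-hept-1-en-1-yl]-2,5-dihydroxy-4-(hydroxymethyl)-7-oxabicyclo[4.1.0]hept-3-en-1-yl]-2-methylbut-2-enoic acid
Conditions: LiOH, THF/H2O, 0 °C to rt; then cold dilute HCl to pH 4
Reagents that add atoms: lithium hydroxide, [Li+].[OH-]
Why: Saponification of the methyl ester: with no carbonyl left on the ring nothing can trigger epoxide opening by enolisation, and a Payne shift would need attack on the fully substituted epoxide carbon, so mild hydrolysis and careful acidification should give the acid with all four stereocentres unchanged.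

**Compound list**

1 | (E)-oct-2-enal | CCCCC/C=C/C=O | starting material
2 | (3E)-1,1-dibromonona-1,3-diene | CCCCC/C=C/C=C(Br)Br | intermediate
3 | lithium (3E)-non-3-en-1-yn-1-ide | CCCCC/C=C/C#C[Li] | intermediate
4 | (4E)-dec-4-en-2-ynal | CCCCC/C=C/C#CC=O | intermediate
5 | 4-bromofuran-2(5H)-one | O=C1C=C(Br)CO1 | starting material
6 | allyltributylstannane [tributyl(prop-2-en-1-yl)stannane] | C=CC[Sn](CCCC)(CCCC)CCCC | starting material
7 | 4-(prop-2-en-1-yl)furan-2(5H)-one | O=C1C=C(CC=C)CO1 | intermediate
8 | methyl methacrylate | C=C(C)C(=O)OC | starting material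
9 | methyl (2E)-2-methyl-4-(5-oxo-2,5-dihydrofuran-3-yl)but-2-enoate | O=C1C=C(C/C=C(\C)C(=O)OC)CO1 | intermediate
10 | methyl (2E)-4-{5-[(tert-butyldimethylsilyl)oxy]furan-3-yl}-2-methylbut-2-enoate | CC(C)(C)[Si](C)(C)Oc1cc(C/C=C(\C)C(=O)OC)co1 | intermediate
11 | methyl (2E)-4-{1-[(tert-butyldimethylsilyl)oxy]-2-formyl-3-[(1E)-hept-1-en-1-yl]-7-oxabicyclo[2.2.1]hepta-2,5-dien-5-yl}-2-methylbut-2-enoate (racemic) | CCCCC/C=C/C1=C(C=O)C2(O[Si](C)(C)C(C)(C)C)C=C(C/C=C(\C)C(=O)OC)C1O2 | intermediate
12 | methyl (2E)-4-{5-[(tert-butyldimethylsilyl)oxy]-4-formyl-3-[(1E)-hept-1-en-1-yl]-2-hydroxyphenyl}-2-methylbut-2-enoate | CCCCC/C=C/c1c(C=O)c(O[Si](C)(C)C(C)(C)C)cc(C/C=C(\C)C(=O)OC)c1O | intermediate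
13 | methyl (2E)-4-{4-formyl-3-[(1E)-hept-1-en-1-yl]-2,5-dihydroxyphenyl}-2-methylbut-2-enoate | CCCCC/C=C/c1c(C=O)c(O)cc(C/C=C(\C)C(=O)OC)c1O | intermediate
14 | methyl (2E)-4-{4-formyl-3-[(1E)-hept-1-en-1-yl]-5-hydroxy-2-methoxyphenyl}-2-methylbut-2-enoate | CCCCC/C=C/c1c(C=O)c(O)cc(C/C=C(\C)C(=O)OC)c1OC | intermediate
15 | methyl (2E)-4-{3-[(1E)-hept-1-en-1-yl]-5-hydroxy-4-(hydroxymethyl)-2-methoxyphenyl}-2-methylbut-2-enoate | CCCCC/C=C/c1c(CO)c(O)cc(C/C=C(\C)C(=O)OC)c1OC | intermediate
16 | methyl (2E)-4-{5-[(1E)-hept-1-en-1-yl]-4-(hydroxymethyl)-6,6-dimethoxy-3-oxocyclohexa-1,4-dien-1-yl}-2-methylbut-2-enoate | CCCCC/C=C/C1=C(CO)C(=O)C=C(C/C=C(\C)C(=O)OC)C1(OC)OC | intermediate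
17 | methyl (2E)-4-[(1R,6S)-3-[(1E)-hept-1-en-1-yl]-4-(hydroxymethyl)-2,2-dimethoxy-5-oxo-7-oxabicyclo[4.1.0]hept-3-en-1-yl]-2-methylbut-2-enoate | CCCCC/C=C/C1=C(CO)C(=O)[C@H]2O[C@@]2(C/C=C(\C)C(=O)OC)C1(OC)OC | intermediate
18 | methyl (2E)-4-[(1R,5R,6R)-3-[(1E)-hept-1-en-1-yl]-5-hydroxy-4-(hydroxymethyl)-2,2-dimethoxy-7-oxabicyclo[4.1.0]hept-3-en-1-yl]-2-methylbut-2-enoate | CCCCC/C=C/C1=C(CO)[C@@H](O)[C@H]2O[C@@]2(C/C=C(\C)C(=O)OC)C1(OC)OC | intermediate
19 | methyl (2E)-4-[(1R,5R,6R)-3-[(1E)-hept-1-en-1-yl]-5-hydroxy-4-(hydroxymethyl)-2-oxo-7-oxabicyclo[4.1.0]hept-3-en-1-yl]-2-methylbut-2-enoate | CCCCC/C=C/C1=C(CO)[C@@H](O)[C@H]2O[C@@]2(C/C=C(\C)C(=O)OC)C1=O | intermediate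
20 | methyl (2E)-4-[(1S,2R,5R,6R)-3-[(1E)-hept-1-en-1-yl]-2,5-dihydroxy-4-(hydroxymethyl)-7-oxabicyclo[4.1.0]hept-3-en-1-yl]-2-methylbut-2-enoate | CCCCC/C=C/C1=C(CO)[C@@H](O)[C@H]2O[C@@]2(C/C=C(\C)C(=O)OC)[C@@H]1O | intermediate
21 | (2E)-4-[(1S,2R,5R,6R)-3-[(1E)-hept-1-en-1-yl]-2,5-dihydroxy-4-(hydroxymethyl)-7-oxabicyclo[4.1.0]hept-3-en-1-yl]-2-methylbut-2-enoic acid | CCCCC/C=C/C1=C(CO)[C@@H](O)[C@H]2O[C@@]2(C/C=C(\C)C(=O)O)[C@@H]1O | target

**Step count and risks**

Total: 14 steps. Longest linear sequence: 12 steps (steps 3 to 14, from 4-bromofuran-2(5H)-one); the ynal branch (steps 1 and 2) joins at step 6.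

Steps most likely to fail:

1. Step 13 (labelled step). The borohydride may fail to reach the ketone from the bound hydroxyl, so that reduction either stalls or proceeds by external attack anti to the epoxide with the wrong facial selectivity. The fallback uses known chemistry, sets out from 19 and comes back at 20. Both free hydroxyls are silylated (TBSOTf, 2,6-lutidine) to give the bis(tert-butyldimethylsilyl) ether F1. Reduction with NaBH4/CeCl3·7H2O, expected to attack anti to the epoxide and to the C5 silyl ether, gives the C2-epimeric alcohol F2. Mitsunobu inversion (4-nitrobenzoic acid, PPh3, DIAD) gives the 4-nitrobenzoate F3 with the required C2 configuration. K2CO3 in MeOH cleaves the aryl ester to the alcohol F4, and HF·pyridine removes both silyl groups.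

2. Step 10. Enantiofacial control by the tartrate aggregate may be poor with the heptenyl diene in place, or the peroxide may add to the other enone alkene or in a 1,6-sense. The fallback replaces reagent control by auxiliary control, sets out from 16 and comes back at 19. The dimethyl ketal is exchanged for the ketal of threo-butane-2,3-diol of the handedness that delivers the (1R,6S)-epoxide (PPTS, benzene, removal of MeOH) to give the C2-symmetric spiroketal F5. Base-mediated epoxidation (t-BuOOH, DBU) is then diastereoselective, and the (1R,6S)-epoxide F6 is separated from its diastereomer by chromatography. Reduction with NaBH4/CeCl3·7H2O gives the syn-epoxy alcohol F7, and hydrolysis of the ketal (aq. HF, MeCN) gives 19.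

3. Step 6. Crowding between the heptenyl group and the furan C4 substituent at the forming bond may slow the cycloaddition, letting decomposition or desilylation of the sensitive furan, or a vinylogous aldol addition to the formyl group, take over. The fallback builds the ring from an unsubstituted furan and brings in the side chain afterwards; it sets out from 4 and comes back at 14. Ynal 4 and commercial 2-(trimethylsilyloxy)furan give, through the oxanorbornadiene cycloadduct F8 and the aryl trimethylsilyl ether F9, after methanolysis the hydroquinone aldehyde F10. The non-chelated hydroxyl is allylated (allyl bromide, K2CO3, acetone) to the allyl ether F11. Aromatic Claisen rearrangement (PhNEt2, 190 °C) can reach only the one free ortho position and gives the C-allyl hydroquinone F12. Selective methylation as in step 7 gives the methyl ether F13, and cross-metathesis with 8 as in step 4 gives 14.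

**Further compounds**

F1 | step 13 | bis(tert-butyldimethylsilyl) ether of 19 (silyl groups on the C5 hydroxyl and on the hydroxymethyl oxygen) | CCCCC/C=C/C1=C(CO[Si](C)(C)C(C)(C)C)[C@@H](O[Si](C)(C)C(C)(C)C)[C@H]2O[C@@]2(C/C=C(\C)C(=O)OC)C1=O
F2 | step 13 | C2-epimeric alcohol from F1 (C2 hydroxyl cis to the epoxide), bis-silyl ether | CCCCC/C=C/C1=C(CO[Si](C)(C)C(C)(C)C)[C@@H](O[Si](C)(C)C(C)(C)C)[C@H]2O[C@@]2(C/C=C(\C)C(=O)OC)[C@H]1O
F3 | step 13 | 4-nitrobenzoate of the C2-inverted alcohol (C2 oxygen trans to the epoxide), bis-silyl ether | CCCCC/C=C/C1=C(CO[Si](C)(C)C(C)(C)C)[C@@H](O[Si](C)(C)C(C)(C)C)[C@H]2O[C@@]2(C/C=C(\C)C(=O)OC)[C@@H]1OC(=O)c1ccc(cc1)[N+](=O)[O-]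
F4 | step 13 | bis(tert-butyldimethylsilyl) ether of 20 | CCCCC/C=C/C1=C(CO[Si](C)(C)C(C)(C)C)[C@@H](O[Si](C)(C)C(C)(C)C)[C@H]2O[C@@]2(C/C=C(\C)C(=O)OC)[C@@H]1O
F5 | step 10 | methyl (2E)-4-[10-[(1E)-hept-1-en-1-yl]-9-(hydroxymethyl)-trans-2,3-dimethyl-8-oxo-1,4-dioxaspiro[4.5]deca-6,9-dien-6-yl]-2-methylbut-2-enoate (one enantiomer; auxiliary stereocentres left unspecified in the SMILES of F5–F7) | CCCCC/C=C/C1=C(CO)C(=O)C=C(C/C=C(\C)C(=O)OC)C12OC(C)C(C)O2
F6 | step 10 | analogue of 17 with the threo-butane-2,3-diyl ketal in place of the two methoxy groups | CCCCC/C=C/C1=C(CO)C(=O)[C@H]2O[C@@]2(C/C=C(\C)C(=O)OC)C13OC(C)C(C)O3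
F7 | step 10 | analogue of 18 with the threo-butane-2,3-diyl ketal in place of the two methoxy groups | CCCCC/C=C/C1=C(CO)[C@@H](O)[C@H]2O[C@@]2(C/C=C(\C)C(=O)OC)C13OC(C)C(C)O3
F8 | step 6 | 3-[(1E)-hept-1-en-1-yl]-1-(trimethylsilyloxy)-7-oxabicyclo[2.2.1]hepta-2,5-diene-2-carbaldehyde (racemic) | CCCCC/C=C/C1=C(C=O)C2(O[Si](C)(C)C)C=CC1O2
F9 | step 6 | 2-[(1E)-hept-1-en-1-yl]-3-hydroxy-6-(trimethylsilyloxy)benzaldehyde | CCCCC/C=C/c1c(C=O)c(O[Si](C)(C)C)ccc1O
F10 | step 6 | 2-[(1E)-hept-1-en-1-yl]-3,6-dihydroxybenzaldehyde | CCCCC/C=C/c1c(C=O)c(O)ccc1O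
F11 | step 6 | 2-[(1E)-hept-1-en-1-yl]-6-hydroxy-3-(prop-2-en-1-yloxy)benzaldehyde | CCCCC/C=C/c1c(C=O)c(O)ccc1OCC=C
F12 | step 6 | 2-[(1E)-hept-1-en-1-yl]-3,6-dihydroxy-4-(prop-2-en-1-yl)benzaldehyde | CCCCC/C=C/c1c(C=O)c(O)cc(CC=C)c1O
F13 | step 6 | 2-[(1E)-hept-1-en-1-yl]-6-hydroxy-3-methoxy-4-(prop-2-en-1-yl)benzaldehyde | CCCCC/C=C/c1c(C=O)c(O)cc(CC=C)c1OC
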